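The target is cut at its two methylene bridges into a resolved ring A triketone, butyrylphloroglucinol (ring B) and a ring C chromene, so everything rests on making that chromene as a single regioisomer. In ring C the pyran oxygen O1 sits on C8a, next to the butyryl-bearing C8, and C4 is bonded to C4a. An aryl 1,1-dimethylpropargyl ether placed on an oxygen ortho to the butyryl group, with the para oxygen silylated, is heated: aromatic Claisen rearrangement to the only free ortho carbon forms the C4–C4a bond, and a hydrogen shift followed by oxa-6π closure re-forms O1–C2, closing the pyran in one operation.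

Key step: step 4

Remark 1: the quaternary carbon of ring A has the (R) descriptor in the tautomer drawn; it is made racemic and resolved, because no catalytic facial control is established for this substrate class.
Remark 2: the para oxygen carries a triisopropylsilyl group rather than a smaller silyl group, because an aryl silyl ether para to a ketone must survive DBU in step 3; its loss there would let the para oxygen be etherified and lead to the wrong chromene.
Remark 3: compounds 1, 2, 5, 13, 14 and 16 are assumed to be commercially available.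

Step 1
Reactants: 1 phloroglucinol; 2 butyryl chloride
Product: 3 1-(2,4,6-trihydroxyphenyl)butan-1-one (butyrylphloroglucinol)
Conditions: AlCl3 (4 equiv), PhNO2/CH2Cl2, 0 °C to 40 °C; aq HCl
Reagents that add atoms: none
Why: Friedel–Crafts C-acylation of the electron-rich triol; the aluminium chelate of the first-formed aryl ketone is deactivated, so monoacylation should prevail.

Step 2
Reactants: 3 butyrylphloroglucinol
Product: 4 1-[2,6-dihydroxy-4-(triisopropylsilyloxy)phenyl]butan-1-one
Conditions: TIPSCl (1.0 equiv), imidazole (2 equiv), DMF, 0 °C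
Reagents that add atoms: triisopropylsilyl chloride, CC(C)[Si](Cl)(C(C)C)C(C)C
Why: Regioselective O-silylation of the most acidic phenol: the para hydroxyl is neither hydrogen-bonded to the ketone nor flanked by the acyl group, so one equivalent of the bulky chlorosilane should take it and leave both ortho hydroxyls free.

Step 3
Reactants: 4 para-O-silylated butyrylphloroglucinol; 5 3-chloro-3-methylbut-1-yne
Product: 6 1-[2-hydroxy-6-(2-methylbut-3-yn-2-yloxy)-4-(triisopropylsilyloxy)phenyl]butan-1-one
Conditions: CuCl2·2H2O (5 mol %), DBU (1.3 equiv), MeCN, 0 °C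
Reagents that add atoms: none
Why: Copper-catalysed propargylic etherification of a phenol (a copper acetylide ionises the tertiary chloride and the phenoxide oxygen captures the resulting allenylidene-type electrophile): the two free hydroxyls of 4 are equivalent, and once one is etherified the other is locked in the chelate to the ketone, so the mono-ether on an oxygen ortho to the butyryl group should result while the triisopropylsilyl ether withstands DBU.

Step 4
Reactants: 6 aryl 1,1-dimethylpropargyl ether
Product: 10 1-[7-hydroxy-2,2-dimethyl-5-(triisopropylsilyloxy)-2H-chromen-8-yl]butan-1-one (8-butyryl-7-hydroxy-5-silyloxy-2,2-dimethyl-2H-chromene), via allenyl cyclohexadienone 7 (not isolated), via ortho-allenylphenol 8 (not isolated), via ortho-quinone methide 9 (not isolated)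
Conditions: degassed o-xylene, 140 °C
Reagents that add atoms: none
Why: Heating triggers an aromatic Claisen ([3,3]) rearrangement of the aryl propargyl ether that forms the C4a–C4 bond and gives allenyl dienone 7, which enolises to allenylphenol 8; a 1,5-hydrogen shift from the new phenolic OH to the central allene carbon then gives ortho-quinone methide 9. The six-membered pyran ring is closed by a thermal disrotatory oxa-6π electrocyclisation of the 1-oxatriene in 9, the carbonyl oxygen bonding to the CMe2 terminus and restoring the aromatic ring. The closest known reaction type is the thermal conversion of aryl 1,1-dimethylpropargyl ethers into 2,2-dimethyl-2H-chromenes. No stereocenter is formed. The step needs regioselectivity twice: of the two carbons ortho to the ether oxygen, the one bearing the butyryl group can only give a dienone that cannot enolise and reverts, so the shift to the hydrogen-bearing carbon is the only productive one; and of the two oxygens flanking that carbon in 9, only the carbonyl oxygen next to the acyl group can close the ring because the other is silylated. Neutral conditions free of base and fluoride disfavour the 5-exo closure of 8 to a benzofuran and keep acid away from the chromene.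

Step 5
Reactants: 10 silylated chromene
Product: 11 1-(5,7-dihydroxy-2,2-dimethyl-2H-chromen-8-yl)butan-1-one
Conditions: TBAF, AcOH, THF, 0 °C
Reagents that add atoms: none
Why: Fluoride cleavage of an aryl silyl ether, fast because the phenoxide para to the ketone is a good leaving group; acetic acid buffers the phenoxide so that the chromene sees neither strong base nor strong acid.

Step 6
Reactants: 11 chromene diol
Product: 12 1-[6-[(dimethylamino)methyl]-5,7-dihydroxy-2,2-dimethyl-2H-chromen-8-yl]butan-1-one
Conditions: CH2(NMe2)2 (3 equiv), MeCN, rt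
Reagents that add atoms: bis(dimethylamino)methane, CN(C)CN(C)C
Why: Phenolic Mannich reaction: the acidic phenol ionises the aminal to the methyleneiminium ion, which attacks C6, the only unsubstituted ring carbon and flanked by two hydroxyls; excess aminal and room temperature should keep the product from losing amine prematurely.

Step 7
Reactants: 13 2-methylbenzene-1,3,5-triol (2-methylphloroglucinol); 14 acetyl chloride
Product: 15 1-(2,4,6-trihydroxy-3-methylphenyl)ethan-1-one
Conditions: AlCl3 (4 equiv), PhNO2/CH2Cl2, 0 °C to rt; aq HCl
Reagents that add atoms: none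
Why: Friedel–Crafts C-acylation; the two unsubstituted ring carbons of 13 are equivalent, so a single monoketone is expected.

Step 8
Reactants: 15 methylphloracetophenone; 16 geranyl bromide
Product: 17 racemic 2-acetyl-4-[(2E)-3,7-dimethylocta-2,6-dien-1-yl]-3,5-dihydroxy-4-methylcyclohexa-2,5-dien-1-one
Conditions: NaOMe (3 equiv), MeOH, 0 °C to rt; aq citric acid, then extraction into aq NaHCO3
Reagents that add atoms: none
Why: Alkylative dearomatisation of an acylphloroglucinol: in methanolic sodium methoxide the phenoxide reacts as a carbon nucleophile and SN2 attack from the methyl-bearing ring carbon on the allylic bromide (E alkene retained) creates the quaternary carbon without facial bias, so 17 is racemic; the strongly acidic triketone should be separable from aromatic C-geranyl and O-geranyl by-products by bicarbonate extraction.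

Step 9
Reactants: 17 racemic ring A triketone
Product: 18 (4R)-2-acetyl-4-[(2E)-3,7-dimethylocta-2,6-dien-1-yl]-3,5-dihydroxy-4-methylcyclohexa-2,5-dien-1-one
Conditions: preparative HPLC, amylose tris(3,5-dimethylphenylcarbamate) stationary phase, hexane/i-PrOH/HCO2H
Reagents that add atoms: none
Why: Resolution by preparative chromatography on a chiral stationary phase: the quaternary stereocenter formed without control in step 8 cannot epimerise, so physical separation of the enantiomers delivers the (R) series, the fraction to be carried on being identified by comparing its ECD curve with the calculated one.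

Step 10
Reactants: 18 (R)-ring A triketone
Product: 19 (4R)-2-acetyl-6-[(dimethylamino)methyl]-4-[(2E)-3,7-dimethylocta-2,6-dien-1-yl]-3,5-dihydroxy-4-methylcyclohexa-2,5-dien-1-one
Conditions: CH2(NMe2)2 (3 equiv), CH2Cl2, 0 °C
Reagents that add atoms: bis(dimethylamino)methane, CN(C)CN(C)C
Why: Mannich reaction of a cyclic 1,3-dicarbonyl compound: the vinylogous acid ionises the aminal and the iminium ion is captured at C6, the only ring carbon that still bears hydrogen, the product being held as an ammonium enolate zwitterion; the stereocenter is not involved.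

Step 11
Reactants: 19 ring A Mannich base; 3 butyrylphloroglucinol
Product: 21 (4R)-2-acetyl-6-[(3-butanoyl-2,4,6-trihydroxyphenyl)methyl]-4-[(2E)-3,7-dimethylocta-2,6-dien-1-yl]-3,5-dihydroxy-4-methylcyclohexa-2,5-dien-1-one (ring A–ring B dimer), via methylene trione 20 (not isolated)
Conditions: 3 (3 equiv), 1,4-dioxane, 70 °C; aq NaH2PO4 wash
Reagents that add atoms: none
Why: Retro-Mannich/Michael sequence: gentle heating expels dimethylamine to give 2-methylene-1,3-dione 20, to which a free ring carbon of 3 adds (Friedel–Crafts-type conjugate addition), the excess of 3 limiting the reaction to one of its two equivalent positions; the quaternary stereocenter is remote and untouched.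

Step 12
Reactants: 12 ring C Mannich base; 21 ring A–ring B dimer
Product: 23 CNP0103039.1, via ring C ortho-quinone methide 22 (not isolated)
Conditions: 1,4-dioxane, 80 °C, dark; aq NaH2PO4 wash
Reagents that add atoms: none
Why: Ortho-quinone methide coupling: thermal loss of dimethylamine from phenolic Mannich base 12 gives 22, and the single remaining ring carbon of ring B in 21, the only carbon nucleophile present, adds to it with rearomatisation (Michael addition) to form the second methylene bridge; no stereocenter is formed or disturbed.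

Compound list
1 | phloroglucinol | Oc1cc(O)cc(O)c1 | starting material
2 | butyryl chloride | CCCC(Cl)=O | starting material
3 | 1-(2,4,6-trihydroxyphenyl)butan-1-one (butyrylphloroglucinol) | CCCC(=O)c1c(O)cc(O)cc1O | intermediate
4 | 1-[2,6-dihydroxy-4-(triisopropylsilyloxy)phenyl]butan-1-one | CCCC(=O)c1c(O)cc(O[Si](C(C)C)(C(C)C)C(C)C)cc1O | intermediate
5 | 3-chloro-3-methylbut-1-yne | CC(C)(Cl)C#C | starting material
6 | 1-[2-hydroxy-6-(2-methylbut-3-yn-2-yloxy)-4-(triisopropylsilyloxy)phenyl]butan-1-one | CCCC(=O)c1c(O)cc(O[Si](C(C)C)(C(C)C)C(C)C)cc1OC(C)(C)C#C | intermediate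
7 | 2-butanoyl-3-hydroxy-6-(3-methylbuta-1,2-dien-1-yl)-5-(triisopropylsilyloxy)cyclohexa-2,4-dien-1-one (racemic, transient) | CCCC(=O)C1=C(O)C=C(O[Si](C(C)C)(C(C)C)C(C)C)C(C=C=C(C)C)C1=O | intermediate
8 | 1-[2,6-dihydroxy-3-(3-methylbuta-1,2-dien-1-yl)-4-(triisopropylsilyloxy)phenyl]butan-1-one | CCCC(=O)c1c(O)cc(O[Si](C(C)C)(C(C)C)C(C)C)c(C=C=C(C)C)c1O | intermediate
9 | 2-butanoyl-3-hydroxy-6-(3-methylbut-2-en-1-ylidene)-5-(triisopropylsilyloxy)cyclohexa-2,4-dien-1-one | CCCC(=O)C1=C(O)C=C(O[Si](C(C)C)(C(C)C)C(C)C)C(=CC=C(C)C)C1=O | intermediate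
10 | 1-[7-hydroxy-2,2-dimethyl-5-(triisopropylsilyloxy)-2H-chromen-8-yl]butan-1-one | CCCC(=O)c1c(O)cc(O[Si](C(C)C)(C(C)C)C(C)C)c2c1OC(C)(C)C=C2 | intermediate
11 | 1-(5,7-dihydroxy-2,2-dimethyl-2H-chromen-8-yl)butan-1-one | CCCC(=O)c1c(O)cc(O)c2c1OC(C)(C)C=C2 | intermediate
12 | 1-[6-[(dimethylamino)methyl]-5,7-dihydroxy-2,2-dimethyl-2H-chromen-8-yl]butan-1-one | CCCC(=O)c1c(O)c(CN(C)C)c(O)c2c1OC(C)(C)C=C2 | intermediate
13 | 2-methylbenzene-1,3,5-triol (2-methylphloroglucinol) | Cc1c(O)cc(O)cc1O | starting material
14 | acetyl chloride | CC(Cl)=O | starting material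
15 | 1-(2,4,6-trihydroxy-3-methylphenyl)ethan-1-one | CC(=O)c1c(O)cc(O)c(C)c1O | intermediate
16 | geranyl bromide, (2E)-1-bromo-3,7-dimethylocta-2,6-diene | CC(C)=CCC/C(C)=C/CBr | starting material
17 | racemic 2-acetyl-4-[(2E)-3,7-dimethylocta-2,6-dien-1-yl]-3,5-dihydroxy-4-methylcyclohexa-2,5-dien-1-one | CC(=O)C1=C(O)C(C)(C/C=C(\C)CCC=C(C)C)C(O)=CC1=O | intermediate
18 | (4R)-2-acetyl-4-[(2E)-3,7-dimethylocta-2,6-dien-1-yl]-3,5-dihydroxy-4-methylcyclohexa-2,5-dien-1-one | CC(=O)C1=C(O)[C@](C)(C/C=C(\C)CCC=C(C)C)C(O)=CC1=O | intermediate
19 | (4R)-2-acetyl-6-[(dimethylamino)methyl]-4-[(2E)-3,7-dimethylocta-2,6-dien-1-yl]-3,5-dihydroxy-4-methylcyclohexa-2,5-dien-1-one | CC(=O)C1=C(O)[C@](C)(C/C=C(\C)CCC=C(C)C)C(O)=C(CN(C)C)C1=O | intermediate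
20 | 2-acetyl-4-[(2E)-3,7-dimethylocta-2,6-dien-1-yl]-3-hydroxy-4-methyl-6-methylidenecyclohex-2-ene-1,5-dione, quaternary carbon arranged as in 18 | CC(=O)C1=C(O)[C@](C)(C/C=C(\C)CCC=C(C)C)C(=O)C(=C)C1=O | intermediate
21 | (4R)-2-acetyl-6-[(3-butanoyl-2,4,6-trihydroxyphenyl)methyl]-4-[(2E)-3,7-dimethylocta-2,6-dien-1-yl]-3,5-dihydroxy-4-methylcyclohexa-2,5-dien-1-one (ring A–ring B dimer) | CC(=O)C1=C(O)[C@](C)(C/C=C(\C)CCC=C(C)C)C(O)=C(Cc2c(O)cc(O)c(C(=O)CCC)c2O)C1=O | intermediate
22 | 8-butanoyl-7-hydroxy-2,2-dimethyl-6-methylidene-2H-chromen-5(6H)-one | CCCC(=O)C1=C(O)C(=C)C(=O)C2=C1OC(C)(C)C=C2 | intermediate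
23 | CNP0103039.1: ring B (butyrylphloroglucinol) linked by one CH2 to C6 of (R)-ring A and by the other CH2 to C6 of the ring C chromene | CCCC(=O)c1c(O)c(CC2=C(O)[C@@](C)(C/C=C(\C)CCC=C(C)C)C(O)=C(C(C)=O)C2=O)c(O)c(Cc2c(O)c3c(c(C(=O)CCC)c2O)OC(C)(C)C=C3)c1O | target

Total step count: 12. Longest linear sequence: 7 steps (steps 1 to 6, then step 12).

Steps most likely to fail

Step 4. The allenylphenol may close by 5-exo attack of the phenol on the allene to a benzofuran instead of undergoing the hydrogen shift. The silyl group may also be lost at the temperature needed, and the quinone methide may oligomerise. Fallback: setting out from 4, the chromene is assembled by condensation with 3-methylbut-2-enal (ethylenediammonium diacetate, toluene, 90 °C). Knoevenagel-type attack of a free ring carbon on the aldehyde gives the benzylic alcohol 1-[2,6-dihydroxy-3-(1-hydroxy-3-methylbut-2-en-1-yl)-4-(triisopropylsilyloxy)phenyl]butan-1-one F1 (not isolated). Its dehydration leads to the same quinone methide 9 and, after oxa-6π closure, back to the route at 10. The two free ring carbons of 4 are equivalent and the para oxygen is blocked, so the regiochemistry stays fixed.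

Step 8. Alkylation may go to the unsubstituted ring carbon (giving an aromatic geranyl isomer) or to oxygen, or a second alkylation may outrun dearomatisation at the methyl-bearing carbon. Fallback: setting out from 15, the unsubstituted ring carbon is blocked first. NBS (1 equiv, MeCN, 0 °C) should give 1-(3-bromo-2,4,6-trihydroxy-5-methylphenyl)ethan-1-one F2. Geranylation with 16 (NaOMe, MeOH) can then dearomatise only at the methyl-bearing carbon and should give racemic 2-acetyl-6-bromo-4-[(2E)-3,7-dimethylocta-2,6-dien-1-yl]-3,5-dihydroxy-4-methylcyclohexa-2,5-dien-1-one F3. Zinc dust in acetic acid at room temperature removes the bromine of the 2-bromo-1,3-dicarbonyl unit reductively and returns to the route at 17.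

Step 12. At the temperature needed to release the quinone methide, the bridge between rings A and B may exchange by retro-Michael cleavage and re-addition, scrambling the partners. The quinone methide may also be captured by an alkene (chromene or geranyl) in a hetero-Diels–Alder reaction or dimerise. Fallback: setting out from 12, 3 and 18 (steps 10 and 11 are then not needed), the order of bridging is reversed so that the more labile bridge to ring A is made last. Heating 12 with excess 3 (dioxane, 80 °C) should give the ring B–ring C dimer 1-[3-[(8-butanoyl-5,7-dihydroxy-2,2-dimethyl-2H-chromen-6-yl)methyl]-2,4,6-trihydroxyphenyl]butan-1-one F4. CH2(NMe2)2 (MeCN, rt) aminomethylates its one free ring B carbon to the Mannich base 1-[3-[(8-butanoyl-5,7-dihydroxy-2,2-dimethyl-2H-chromen-6-yl)methyl]-5-[(dimethylamino)methyl]-2,4,6-trihydroxyphenyl]butan-1-one F5. Warming F5 with 18 (dioxane, 60 °C) releases the ring B ortho-quinone methide F6 (not isolated), which is captured by C6 of the triketone, and the route is rejoined at 23.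

Further compounds
F1 | step 4 | 1-[2,6-dihydroxy-3-(1-hydroxy-3-methylbut-2-en-1-yl)-4-(triisopropylsilyloxy)phenyl]butan-1-one (not isolated) | CCCC(=O)c1c(O)cc(O[Si](C(C)C)(C(C)C)C(C)C)c(C(O)C=C(C)C)c1O
F2 | step 8 | 1-(3-bromo-2,4,6-trihydroxy-5-methylphenyl)ethan-1-one | CC(=O)c1c(O)c(Br)c(O)c(C)c1O
F3 | step 8 | racemic 2-acetyl-6-bromo-4-[(2E)-3,7-dimethylocta-2,6-dien-1-yl]-3,5-dihydroxy-4-methylcyclohexa-2,5-dien-1-one | CC(=O)C1=C(O)C(C)(C/C=C(\C)CCC=C(C)C)C(O)=C(Br)C1=O
F4 | step 12 | 1-[3-[(8-butanoyl-5,7-dihydroxy-2,2-dimethyl-2H-chromen-6-yl)methyl]-2,4,6-trihydroxyphenyl]butan-1-one | CCCC(=O)c1c(O)cc(O)c(Cc2c(O)c3c(c(C(=O)CCC)c2O)OC(C)(C)C=C3)c1O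
F5 | step 12 | 1-[3-[(8-butanoyl-5,7-dihydroxy-2,2-dimethyl-2H-chromen-6-yl)methyl]-5-[(dimethylamino)methyl]-2,4,6-trihydroxyphenyl]butan-1-one | CCCC(=O)c1c(O)c(CN(C)C)c(O)c(Cc2c(O)c3c(c(C(=O)CCC)c2O)OC(C)(C)C=C3)c1O
F6 | step 12 | ring B ortho-quinone methide (not isolated) | CCCC(=O)C1=C(O)C(=C)C(=O)C(Cc2c(O)c3c(c(C(=O)CCC)c2O)OC(C)(C)C=C3)=C1O
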